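**Retrosynthetic overview**
1. Target 10 ⇐ 9: the formyl group is unmasked last, by base-induced N–O fragmentation of a benzylic N-alkoxyphthalimide.
2. 9 ⇐ dione 6 + guaiazulene 7: Friedel–Crafts hydroxyalkylation at C2 of an indane-1,2-dione, then dehydration, gives the C2–azulenyl bond and the indenone C2=C3 bond.
3. 6 ⇐ 5: α-oxygenation of the indanone with SeO2.
4. 5 ⇐ 4: key step, site-selective benzylic C–H to C–O bond formation at the C4 methyl group; this oxygen becomes the aldehyde oxygen.
5. 4 ⇐ p-xylene 1 + crotonic acid 2. Ring order: benzene ring bought, five-membered carbocycle closed first (step 1), azulene bicycle bought intact and joined last.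

Assumption: the target SMILES has no stereocentre and no defined axis, so the target is one achiral compound. C3 of 4–6 is racemic, 8 is a diastereomer mixture, and this centre becomes sp2 in step 4.

Abbreviations: NHPI = N-hydroxyphthalimide; HFIP = 1,1,1,3,3,3-hexafluoropropan-2-ol; PPA = polyphosphoric acid.

**Step 1**
Reactants: 1 p-xylene (1,4-dimethylbenzene, 3 equiv); 2 crotonic acid ((E)-but-2-enoic acid)
Product: 4 3,4,7-trimethyl-2,3-dihydro-1H-inden-1-one (racemic), via aryl enone 3 (not isolated)
Conditions: PPA, 90 °C, 3 h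
Reagents that add atoms: none
Why: Friedel–Crafts acylation of p-xylene (all four ring positions are equivalent) is followed by Nazarov-type ring closure (intramolecular Friedel–Crafts alkylation) at the only free ortho position, and C3 forms racemic, which does not matter because it becomes sp2 in step 4.

**Step 2**
Reactants: 4 3,4,7-trimethyl-2,3-dihydro-1H-inden-1-one
Product: 5 2-[(3,7-dimethyl-1-oxo-2,3-dihydro-1H-inden-4-yl)methoxy]-1H-isoindole-1,3(2H)-dione (racemic)
Conditions: NHPI (2 equiv), PhI(OAc)2 (1.2 equiv, in portions), HFIP, 40 °C, Ar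
Reagents that add atoms: N-hydroxyphthalimide, O=C1c2ccccc2C(=O)N1O
Why: Proposed new method: a site-selective cross-dehydrogenative C–O coupling in which the electrophilic phthalimide-N-oxyl radical (from NHPI and PhI(OAc)2) abstracts hydrogen only from the C4 methyl group, because HFIP hydrogen-bonds to the ketone and so polarity-deactivates the C7 methyl (ortho to and conjugated with C=O), the C2 methylene (alpha) and the C3 methine (beta, shielded, and held near the arene plane by peri strain with the C4 methyl so that benzylic overlap is poor), after which the primary benzylic radical is captured by a second, persistent N-oxyl radical to form the C–O bond and the electron-poor N-alkoxyimide resists a second abstraction; the closest known reaction type is the NHPI/PhI(OAc)2 benzylic C–H aminoxylation of simple alkylarenes used in excess, together with NHPI-mediated methylarene oxidation in HFIP.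

**Step 3**
Reactants: 5 2-[(3,7-dimethyl-1-oxo-2,3-dihydro-1H-inden-4-yl)methoxy]-1H-isoindole-1,3(2H)-dione
Product: 6 2-[(3,7-dimethyl-1,2-dioxo-2,3-dihydro-1H-inden-4-yl)methoxy]-1H-isoindole-1,3(2H)-dione (racemic)
Conditions: SeO2 (1.2 equiv), 1,4-dioxane/H2O 30:1, 95 °C
Reagents that add atoms: selenium dioxide, O=[Se]=O
Why: Riley oxidation, in which SeO2 reacts with the enol of the only α-methylene (C2) by an ene reaction and [2,3]-sigmatropic shift and then loses selenium and water to give the 1,2-dione, while the N-alkoxyimide and the aryl methyl group are inert.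

**Step 4**
Reactants: 6 2-[(3,7-dimethyl-1,2-dioxo-2,3-dihydro-1H-inden-4-yl)methoxy]-1H-isoindole-1,3(2H)-dione; 7 guaiazulene (1,4-dimethyl-7-(propan-2-yl)azulene, 0.95 equiv)
Product: 10 3,7-dimethyl-2-[3,8-dimethyl-5-(propan-2-yl)azulen-1-yl]-1-oxo-1H-indene-4-carbaldehyde (the target), via ketol 8 (not isolated), via N-alkoxyphthalimide indenone 9 (not isolated)
Conditions: TsOH·H2O (10 mol%), MeCN, 25 to 45 °C, Ar; then DBU (3 equiv), 60 °C
Reagents that add atoms: none
Why: Friedel–Crafts hydroxyalkylation by the nucleophilic C3 of guaiazulene at the more electrophilic, non-conjugated C2 carbonyl gives ketol 8, acid-catalysed E1 dehydration through the azulenylium-stabilised cation with loss of H-3 gives indenone 9 (erasing the C3 centre), and a base-induced Kornblum–DeLaMare-type fragmentation of the benzylic N-alkoxyphthalimide (phthalimide anion leaves from oxygen) then releases the aldehyde only after the acid is quenched, so guaiazulene never meets a free aldehyde under acid.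

**Compound list**
1 | p-xylene (1,4-dimethylbenzene) | Cc1ccc(C)cc1 | starting material
2 | crotonic acid ((E)-but-2-enoic acid) | C/C=C/C(=O)O | starting material
3 | (E)-1-(2,5-dimethylphenyl)but-2-en-1-one | C/C=C/C(=O)c1cc(C)ccc1C | intermediate (not isolated)
4 | 3,4,7-trimethyl-2,3-dihydro-1H-inden-1-one (racemic) | CC1CC(=O)c2c(C)ccc(C)c21 | intermediate
5 | 2-[(3,7-dimethyl-1-oxo-2,3-dihydro-1H-inden-4-yl)methoxy]-1H-isoindole-1,3(2H)-dione (racemic) | CC1CC(=O)c2c(C)ccc(CON3C(=O)c4ccccc4C3=O)c21 | intermediate
6 | 2-[(3,7-dimethyl-1,2-dioxo-2,3-dihydro-1H-inden-4-yl)methoxy]-1H-isoindole-1,3(2H)-dione (racemic) | CC1C(=O)C(=O)c2c(C)ccc(CON3C(=O)c4ccccc4C3=O)c21 | intermediate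
7 | guaiazulene (1,4-dimethyl-7-(propan-2-yl)azulene) | CC1=CC=C(C(C)C)C=C2C(C)=CC=C12 | starting material
8 | 2-({2-hydroxy-3,7-dimethyl-2-[3,8-dimethyl-5-(propan-2-yl)azulen-1-yl]-1-oxo-2,3-dihydro-1H-inden-4-yl}methoxy)-1H-isoindole-1,3(2H)-dione (diastereomer mixture, racemic) | CC1C(O)(c2cc(C)c3cc(C(C)C)ccc(C)c2-3)C(=O)c2c(C)ccc(CON4C(=O)c5ccccc5C4=O)c21 | intermediate (not isolated)
9 | 2-({3,7-dimethyl-2-[3,8-dimethyl-5-(propan-2-yl)azulen-1-yl]-1-oxo-1H-inden-4-yl}methoxy)-1H-isoindole-1,3(2H)-dione | CC1=C(c2cc(C)c3cc(C(C)C)ccc(C)c2-3)C(=O)c2c(C)ccc(CON4C(=O)c5ccccc5C4=O)c21 | intermediate (not isolated)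
10 | 3,7-dimethyl-2-[3,8-dimethyl-5-(propan-2-yl)azulen-1-yl]-1-oxo-1H-indene-4-carbaldehyde (achiral) | CC1=C(c2cc(C)c3cc(C(C)C)ccc(C)c2-3)C(=O)c2c(C)ccc(C=O)c21 | target

**Totals and risks**
Total steps: 4. Longest linear sequence: 4 steps (1 → 4 → 5 → 6 → 10); guaiazulene 7 is used as bought.

Most likely to fail:

1. Step 2 (the proposed new C–H aminoxylation). The risk is competing attack at the C7 methyl or the C3 methine, or α-acetoxylation of the ketone by PhI(OAc)2. The fallback uses known chemistry only, sets out from crotonic acid 2 and comes back at 5. Acid 2 is converted with SOCl2 into (E)-but-2-enoyl chloride F1. This acylates 4-bromotoluene F2 (bought) under AlCl3 in CH2Cl2 at 0 °C, ortho to the methyl group, to give (E)-1-(5-bromo-2-methylphenyl)but-2-en-1-one F3. Hot concentrated H2SO4 closes F3 next to the bromine (Nazarov-type cyclisation) to 4-bromo-3,7-dimethyl-2,3-dihydro-1H-inden-1-one F4, in which the halogen marks the future formyl carbon without ambiguity. Stille coupling of F4 with Bu3SnCH2OH (Pd(PPh3)4, dioxane, 100 °C) gives 4-(hydroxymethyl)-3,7-dimethyl-2,3-dihydro-1H-inden-1-one F5. A Mitsunobu reaction of F5 with N-hydroxyphthalimide (PPh3, DIAD, THF) forms the benzylic C–O bond and gives 5.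

2. Step 3 (SeO2 oxidation). The risk is over-oxidation at the tertiary C3–H next to the new carbonyl, or loss of material through the enol tautomer. The fallback sets out from 5 and comes back at 6. Ketone 5 is nitrosated at C2 with isoamyl nitrite and HCl (a C–N bond in place of the C–O bond) to give 2-{[2-(hydroxyimino)-3,7-dimethyl-1-oxo-2,3-dihydro-1H-inden-4-yl]methoxy}-1H-isoindole-1,3(2H)-dione F6. Oxime exchange of F6 with aqueous formaldehyde and HCl gives 6.

3. Step 4 (azulene union and unmasking in one flask). The risk is slow ionisation of the α-keto carbinol 8, acyloin-type rearrangement of 8, or base damage (for example at the vinylogously acidic C3 methyl of 9) during the fragmentation. The fallback sets out from 6 and comes back at 9. Dione 6 is trapped in its 2-hydroxyindenone tautomeric form with Tf2O and 2,6-lutidine as 4-{[(1,3-dioxo-1,3-dihydro-2H-isoindol-2-yl)oxy]methyl}-3,7-dimethyl-1-oxo-1H-inden-2-yl trifluoromethanesulfonate F7. F7 is joined to 7 at the azulene C3 position by palladium-catalysed direct C–H coupling (Pd(OAc)2, KOAc, DMA, 100 °C), which replaces the acid-mediated Friedel–Crafts step by a cross-coupling on a finished indenone. Compound 9 is then isolated and fragmented with DBU as in the second half of step 4.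

**Further compounds**
F1 | step 2 | (E)-but-2-enoyl chloride | C/C=C/C(Cl)=O
F2 | step 2 | 4-bromotoluene (bought) | Cc1ccc(Br)cc1
F3 | step 2 | (E)-1-(5-bromo-2-methylphenyl)but-2-en-1-one | C/C=C/C(=O)c1cc(Br)ccc1C
F4 | step 2 | 4-bromo-3,7-dimethyl-2,3-dihydro-1H-inden-1-one (racemic) | CC1CC(=O)c2c(C)ccc(Br)c21
F5 | step 2 | 4-(hydroxymethyl)-3,7-dimethyl-2,3-dihydro-1H-inden-1-one (racemic) | CC1CC(=O)c2c(C)ccc(CO)c21
F6 | step 3 | 2-{[2-(hydroxyimino)-3,7-dimethyl-1-oxo-2,3-dihydro-1H-inden-4-yl]methoxy}-1H-isoindole-1,3(2H)-dione (racemic) | CC1C(=NO)C(=O)c2c(C)ccc(CON3C(=O)c4ccccc4C3=O)c21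
F7 | step 4 | 4-{[(1,3-dioxo-1,3-dihydro-2H-isoindol-2-yl)oxy]methyl}-3,7-dimethyl-1-oxo-1H-inden-2-yl trifluoromethanesulfonate | CC1=C(OS(=O)(=O)C(F)(F)F)C(=O)c2c(C)ccc(CON3C(=O)c4ccccc4C3=O)c21
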